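**Retrosynthetic overview** (rings: A = catechol ring with the meta ether, B = para-phenylene, C = catechol ring with the ortho ether, D = ortho-phenylene)
1. Target ⇐ fourfold O-demethylation and C=C hydrogenation of a macrocyclic stilbene tetramethyl ether.
2. The 17-membered macrocycle, the only ring built, is closed last by an intramolecular Wittig reaction that forms the A–D two-carbon bridge.
3. The open-chain precursor ⇐ a bibenzyl from an α-aryl cinnamic acid (decarboxylation, hydrogenation), itself made by the key intermolecular Perkin-type aldol condensation of an AB arylacetic acid with a CD aldehyde (B–C bridge).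
4. AB acid ⇐ SNAr of methyl 3-hydroxy-4,5-dimethoxybenzoate on 4-fluorobenzaldehyde, then one-carbon homologation; CD aldehyde ⇐ SNAr of 2-hydroxy-3,4-dimethoxybenzaldehyde on 2-fluorobenzonitrile.
5. All four benzene rings come from the starting materials; ester (ring A) and nitrile (ring D) are the differentiated handles for the ring closure.

Assumption: the target has no stereocentre (achiral as drawn), so no enantiocontrol is needed, and alkene geometry in intermediates is irrelevant because both C=C bonds are hydrogenated; phenols 1 and 4 are taken as catalogue compounds.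

**Route**

Step 1
Reactants: 1 2-hydroxy-3,4-dimethoxybenzaldehyde; 2 2-fluorobenzonitrile
Product: 3 2-(6-formyl-2,3-dimethoxyphenoxy)benzonitrile
Conditions: K2CO3, DMF, 110 °C
Reagents that add atoms: none
Why: SNAr (nucleophilic aromatic substitution) in which the phenoxide of 1 displaces fluoride activated by the ortho nitrile, which also serves as a masked aldehyde distinct from every other carbonyl group in the route.

Step 2
Reactants: 4 methyl 3-hydroxy-4,5-dimethoxybenzoate; 5 4-fluorobenzaldehyde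
Product: 6 methyl 3-(4-formylphenoxy)-4,5-dimethoxybenzoate
Conditions: K2CO3, DMF, 120 °C
Reagents that add atoms: none
Why: SNAr on a para-formyl-activated aryl fluoride, a standard and high-yielding diaryl ether synthesis that leaves the methyl ester untouched.

Step 3
Reactants: 6 methyl 3-(4-formylphenoxy)-4,5-dimethoxybenzoate
Product: 7 methyl 3,4-dimethoxy-5-[4-(2-methoxyethenyl)phenoxy]benzoate (E/Z mixture)
Conditions: Ph3P(CH2OMe)Cl, KOtBu, THF, 0 °C to rt
Reagents that add atoms: (methoxymethyl)triphenylphosphonium chloride, COC[P+](c1ccccc1)(c1ccccc1)c1ccccc1.[Cl-]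
Why: Wittig olefination with the preformed methoxymethylene ylide reacts only at the aldehyde and gives the enol ether needed for one-carbon homologation (its geometry is inconsequential).

Step 4
Reactants: 7 methyl 3,4-dimethoxy-5-[4-(2-methoxyethenyl)phenoxy]benzoate
Product: 8 methyl 3,4-dimethoxy-5-[4-(2-oxoethyl)phenoxy]benzoate
Conditions: 2 M aq. HCl, THF, 50 °C; used crude
Reagents that add atoms: water, O
Why: Acid-catalysed enol ether hydrolysis releases the arylacetaldehyde under conditions too mild to cleave the aryl methyl ester.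

Step 5
Reactants: 8 methyl 3,4-dimethoxy-5-[4-(2-oxoethyl)phenoxy]benzoate
Product: 9 {4-[2,3-dimethoxy-5-(methoxycarbonyl)phenoxy]phenyl}acetic acid
Conditions: NaClO2, NaH2PO4, 2-methyl-2-butene, t-BuOH/H2O, rt
Reagents that add atoms: sodium chlorite, [Na+].[O-]Cl=O
Why: Pinnick oxidation converts the aldehyde into the acid chemoselectively, the alkene scavenger protecting the electron-rich rings from hypochlorite.

Step 6
Reactants: 9 {4-[2,3-dimethoxy-5-(methoxycarbonyl)phenoxy]phenyl}acetic acid; 3 2-(6-formyl-2,3-dimethoxyphenoxy)benzonitrile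
Product: 11 (2E)-3-[2-(2-cyanophenoxy)-3,4-dimethoxyphenyl]-2-{4-[2,3-dimethoxy-5-(methoxycarbonyl)phenoxy]phenyl}prop-2-enoic acid, via mixed acetic anhydride 10 (not isolated)
Conditions: Ac2O, Et3N, 120 °C; then H2O, aq. HCl
Reagents that add atoms: none
Why: Perkin condensation, an intermolecular aldol-type reaction in which the amine-generated enolate of mixed anhydride 10 adds to the non-enolisable aldehyde 3 and loss of acetate gives the E acid (aryl groups cis), joining the AB and CD fragments.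

Step 7
Reactants: 11 (2E)-3-[2-(2-cyanophenoxy)-3,4-dimethoxyphenyl]-2-{4-[2,3-dimethoxy-5-(methoxycarbonyl)phenoxy]phenyl}prop-2-enoic acid
Product: 12 methyl 3-(4-{(Z)-2-[2-(2-cyanophenoxy)-3,4-dimethoxyphenyl]ethenyl}phenoxy)-4,5-dimethoxybenzoate
Conditions: Cu powder, quinoline, 210 °C
Reagents that add atoms: none
Why: Copper-mediated protodecarboxylation of an α-aryl cinnamic acid proceeds with retention to the cis-stilbene, and the ester, nitrile and aryl ethers are thermally stable.

Step 8
Reactants: 12 methyl 3-(4-{(Z)-2-[2-(2-cyanophenoxy)-3,4-dimethoxyphenyl]ethenyl}phenoxy)-4,5-dimethoxybenzoate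
Product: 13 methyl 3-(4-{2-[2-(2-cyanophenoxy)-3,4-dimethoxyphenyl]ethyl}phenoxy)-4,5-dimethoxybenzoate
Conditions: H2 (1 atm), 5% Pd/C, EtOAc, rt, stopped at 1 equiv uptake
Reagents that add atoms: none
Why: Catalytic hydrogenation saturates the stilbene far faster than it touches the aryl nitrile under neutral conditions at 1 atm, giving the B–C bibenzyl bridge.

Step 9
Reactants: 13 methyl 3-(4-{2-[2-(2-cyanophenoxy)-3,4-dimethoxyphenyl]ethyl}phenoxy)-4,5-dimethoxybenzoate
Product: 15 2-[6-(2-{4-[5-(hydroxymethyl)-2,3-dimethoxyphenoxy]phenyl}ethyl)-2,3-dimethoxyphenoxy]benzaldehyde, via NH-aldimine 14 (not isolated)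
Conditions: DIBAL-H (4.5 equiv), CH2Cl2, −78 to 0 °C; then 1 M aq. HCl, rt
Reagents that add atoms: water, O
Why: DIBAL-H reduction takes the ester to the benzylic alcohol while the nitrile stops at the N-aluminio aldimine, which acidic work-up hydrolyses through 14 to the aldehyde, so the two termini emerge differentiated in one operation.

Step 10
Reactants: 15 2-[6-(2-{4-[5-(hydroxymethyl)-2,3-dimethoxyphenoxy]phenyl}ethyl)-2,3-dimethoxyphenoxy]benzaldehyde
Product: 16 {[3-(4-{2-[2-(2-formylphenoxy)-3,4-dimethoxyphenyl]ethyl}phenoxy)-4,5-dimethoxyphenyl]methyl}triphenylphosphonium bromide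
Conditions: PPh3·HBr, MeCN, reflux
Reagents that add atoms: triphenylphosphine hydrobromide, [Br-].c1ccc(cc1)[PH+](c1ccccc1)c1ccccc1
Why: Phosphonium salt formation by acid-promoted substitution of the para-methoxy-activated benzylic alcohol (through the benzylic bromide) is compatible with the free aryl aldehyde.

Step 11
Reactants: 16 {[3-(4-{2-[2-(2-formylphenoxy)-3,4-dimethoxyphenyl]ethyl}phenoxy)-4,5-dimethoxyphenyl]methyl}triphenylphosphonium bromide
Product: 18 macrocyclic stilbene tetramethyl ether (tetra-O-methyl target with CH=CH in the A–D bridge; E/Z mixture), via phosphonium ylide 17 (not isolated)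
Conditions: NaOMe, CH2Cl2, rt, syringe-pump addition of 16 (about 1 mM final)
Reagents that add atoms: none
Why: Intramolecular Wittig reaction of the semi-stabilised benzylic ylide with the aryl aldehyde under high dilution closes the 17-membered ring, the standard macrocyclisation for this class of macrocyclic bis(bibenzyls).

Step 12
Reactants: 18 macrocyclic stilbene tetramethyl ether
Product: 19 tetra-O-methyl ether of the target
Conditions: H2 (1 atm), 10% Pd/C, EtOAc/THF, rt
Reagents that add atoms: none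
Why: Catalytic hydrogenation of the stilbene double bond gives the second bibenzyl bridge and removes the E/Z issue, with nothing else reducible present.

Step 13
Reactants: 19 tetra-O-methyl ether of the target
Product: 20 target bis(bibenzyl) tetraphenol
Conditions: BBr3 (8 equiv), CH2Cl2, −78 °C to rt; then H2O (under argon)
Reagents that add atoms: none
Why: BBr3 Lewis-acid ether cleavage removes all four aryl methyl groups while the diaryl ether bonds, which have no alkyl carbon for bromide to attack, survive.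

**Compound list**
1 | 2-hydroxy-3,4-dimethoxybenzaldehyde | COc1ccc(C=O)c(O)c1OC | starting material
2 | 2-fluorobenzonitrile | N#Cc1ccccc1F | starting material
3 | 2-(6-formyl-2,3-dimethoxyphenoxy)benzonitrile | COc1ccc(C=O)c(Oc2ccccc2C#N)c1OC | intermediate
4 | methyl 3-hydroxy-4,5-dimethoxybenzoate | COC(=O)c1cc(O)c(OC)c(OC)c1 | starting material
5 | 4-fluorobenzaldehyde | O=Cc1ccc(F)cc1 | starting material
6 | methyl 3-(4-formylphenoxy)-4,5-dimethoxybenzoate | COC(=O)c1cc(OC)c(OC)c(Oc2ccc(C=O)cc2)c1 | intermediate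
7 | methyl 3,4-dimethoxy-5-[4-(2-methoxyethenyl)phenoxy]benzoate (E/Z mixture) | COC(=O)c1cc(OC)c(OC)c(Oc2ccc(C=COC)cc2)c1 | intermediate
8 | methyl 3,4-dimethoxy-5-[4-(2-oxoethyl)phenoxy]benzoate | COC(=O)c1cc(OC)c(OC)c(Oc2ccc(CC=O)cc2)c1 | intermediate
9 | {4-[2,3-dimethoxy-5-(methoxycarbonyl)phenoxy]phenyl}acetic acid | COC(=O)c1cc(OC)c(OC)c(Oc2ccc(CC(O)=O)cc2)c1 | intermediate
10 | acetic {4-[2,3-dimethoxy-5-(methoxycarbonyl)phenoxy]phenyl}acetic anhydride (not isolated) | COC(=O)c1cc(OC)c(OC)c(Oc2ccc(CC(=O)OC(C)=O)cc2)c1 | intermediate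
11 | (2E)-3-[2-(2-cyanophenoxy)-3,4-dimethoxyphenyl]-2-{4-[2,3-dimethoxy-5-(methoxycarbonyl)phenoxy]phenyl}prop-2-enoic acid | COC(=O)c1cc(OC)c(OC)c(Oc2ccc(cc2)/C(C(O)=O)=C\c2ccc(OC)c(OC)c2Oc2ccccc2C#N)c1 | intermediate
12 | methyl 3-(4-{(Z)-2-[2-(2-cyanophenoxy)-3,4-dimethoxyphenyl]ethenyl}phenoxy)-4,5-dimethoxybenzoate | COC(=O)c1cc(OC)c(OC)c(Oc2ccc(cc2)/C=C\c2ccc(OC)c(OC)c2Oc2ccccc2C#N)c1 | intermediate
13 | methyl 3-(4-{2-[2-(2-cyanophenoxy)-3,4-dimethoxyphenyl]ethyl}phenoxy)-4,5-dimethoxybenzoate | COC(=O)c1cc(OC)c(OC)c(Oc2ccc(CCc3ccc(OC)c(OC)c3Oc3ccccc3C#N)cc2)c1 | intermediate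
14 | [3-(4-{2-[2-(2-(iminomethyl)phenoxy)-3,4-dimethoxyphenyl]ethyl}phenoxy)-4,5-dimethoxyphenyl]methanol (not isolated) | OCc1cc(OC)c(OC)c(Oc2ccc(CCc3ccc(OC)c(OC)c3Oc3ccccc3C=N)cc2)c1 | intermediate
15 | 2-[6-(2-{4-[5-(hydroxymethyl)-2,3-dimethoxyphenoxy]phenyl}ethyl)-2,3-dimethoxyphenoxy]benzaldehyde | OCc1cc(OC)c(OC)c(Oc2ccc(CCc3ccc(OC)c(OC)c3Oc3ccccc3C=O)cc2)c1 | intermediate
16 | {[3-(4-{2-[2-(2-formylphenoxy)-3,4-dimethoxyphenyl]ethyl}phenoxy)-4,5-dimethoxyphenyl]methyl}triphenylphosphonium bromide | [Br-].O=Cc1ccccc1Oc1c(CCc2ccc(Oc3cc(C[P+](c4ccccc4)(c4ccccc4)c4ccccc4)cc(OC)c3OC)cc2)ccc(OC)c1OC | intermediate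
17 | corresponding benzylidene triphenylphosphorane (ylide of 16, not isolated) | O=Cc1ccccc1Oc1c(CCc2ccc(Oc3cc(C=P(c4ccccc4)(c4ccccc4)c4ccccc4)cc(OC)c3OC)cc2)ccc(OC)c1OC | intermediate
18 | macrocyclic stilbene tetramethyl ether (E/Z mixture at the A–D CH=CH) | COc1cc2cc(c1OC)Oc1ccc(cc1)CCc1ccc(OC)c(OC)c1Oc1ccccc1C=C2 | intermediate
19 | tetra-O-methyl ether of the target | COc1cc2cc(c1OC)Oc1ccc(cc1)CCc1ccc(OC)c(OC)c1Oc1ccccc1CC2 | intermediate
20 | CNP0114693.0 (macrocyclic bis(bibenzyl) tetraphenol, achiral) | Oc1cc2cc(c1O)Oc1ccc(cc1)CCc1ccc(O)c(O)c1Oc1ccccc1CC2 | target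

**Summary**
Total steps: 13. Longest linear sequence: 12 steps (4 → 20 through steps 2–13); the CD branch (step 1) joins at step 6.

**Three steps most likely to fail, with fallbacks**

Step 6 (Perkin condensation; the ortho-aryloxy, para-methoxy aldehyde 3 is hindered and electron-rich). The fallback sets out from 9 (with 3) and comes back at 12. Acid 9 is deprotonated twice with LiHMDS (2.2 equiv, THF, −78 °C) and the enediolate is added to aldehyde 3 in an Ivanov-type aldol addition. This gives 3-[2-(2-cyanophenoxy)-3,4-dimethoxyphenyl]-3-hydroxy-2-{4-[2,3-dimethoxy-5-(methoxycarbonyl)phenoxy]phenyl}propanoic acid F1 as a diastereomer mixture. Heating F1 with DMF dimethyl acetal (CHCl3, reflux) effects decarboxylative dehydration to stilbene 12 together with its E isomer, both of which give 13 in step 8; compound 11 and the high-temperature step are bypassed.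

Step 7 (Cu/quinoline decarboxylation at 210 °C; tar formation or loss of material is possible). The fallback sets out from 11 and comes back at 13. The acrylic acid is first hydrogenated (H2, 1–3 atm, Pd/C, EtOAc, monitored) to 3-[2-(2-cyanophenoxy)-3,4-dimethoxyphenyl]-2-{4-[2,3-dimethoxy-5-(methoxycarbonyl)phenoxy]phenyl}propanoic acid F2. F2 is coupled with N-hydroxypyridine-2-thione (DCC, DMAP, CH2Cl2, dark) to give the Barton ester 2-thioxopyridin-1(2H)-yl 3-[2-(2-cyanophenoxy)-3,4-dimethoxyphenyl]-2-{4-[2,3-dimethoxy-5-(methoxycarbonyl)phenoxy]phenyl}propanoate F3. Irradiation of F3 with t-BuSH (visible light, THF, rt) gives bibenzyl 13 by radical reductive decarboxylation through the benzylic radical.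

Step 11 (macrocyclisation; the 17-membered ring with a para-phenylene is strained and oligomerisation competes). The fallback sets out from 15 and comes back at 18. The benzylic alcohol of 15 is oxidised with activated MnO2 (CH2Cl2, rt) to the dialdehyde 3-(4-{2-[2-(2-formylphenoxy)-3,4-dimethoxyphenyl]ethyl}phenoxy)-4,5-dimethoxybenzaldehyde F4. The ring is then closed by intramolecular McMurry reductive coupling (TiCl4, Zn, pyridine, THF, reflux, syringe-pump addition), which gives macrocyclic stilbene 18 directly.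

**Further compounds**
F1 | step 6 | 3-[2-(2-cyanophenoxy)-3,4-dimethoxyphenyl]-3-hydroxy-2-{4-[2,3-dimethoxy-5-(methoxycarbonyl)phenoxy]phenyl}propanoic acid (diastereomer mixture, racemic) | COC(=O)c1cc(OC)c(OC)c(Oc2ccc(cc2)C(C(O)=O)C(O)c2ccc(OC)c(OC)c2Oc2ccccc2C#N)c1
F2 | step 7 | 3-[2-(2-cyanophenoxy)-3,4-dimethoxyphenyl]-2-{4-[2,3-dimethoxy-5-(methoxycarbonyl)phenoxy]phenyl}propanoic acid (racemic) | COC(=O)c1cc(OC)c(OC)c(Oc2ccc(cc2)C(C(O)=O)Cc2ccc(OC)c(OC)c2Oc2ccccc2C#N)c1
F3 | step 7 | 2-thioxopyridin-1(2H)-yl 3-[2-(2-cyanophenoxy)-3,4-dimethoxyphenyl]-2-{4-[2,3-dimethoxy-5-(methoxycarbonyl)phenoxy]phenyl}propanoate (racemic) | COC(=O)c1cc(OC)c(OC)c(Oc2ccc(cc2)C(Cc2ccc(OC)c(OC)c2Oc2ccccc2C#N)C(=O)On2ccccc2=S)c1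
F4 | step 11 | 3-(4-{2-[2-(2-formylphenoxy)-3,4-dimethoxyphenyl]ethyl}phenoxy)-4,5-dimethoxybenzaldehyde | O=Cc1cc(OC)c(OC)c(Oc2ccc(CCc3ccc(OC)c(OC)c3Oc3ccccc3C=O)cc2)c1
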